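## The problem

The target is a labdane. It has a trans-fused decalin (ring A: C1–C5 and C10; ring B: C5–C10) with a gem-dimethyl group at C4 and an angular methyl (C20) at C10. A carboxylic acid (C17) sits on the C7=C8 double bond, an α-oriented (R)-2-methylbutanoyloxy group on C6, and a two-carbon chain (C11, C12) on C9 ends in an α-substituted butenolide (C13–C16). Four ring stereocentres are contiguous (5S,6S,9R,10R) and a fifth lies in the acyl group. Only C5 and the quaternary C10 need an outside source of chirality: the axial C10 methyl blocks the β face of ring B and can steer reagents to the α face at C9 (side chain equatorial) and at C6 (oxygen α). The fragile parts are the butenolide (bases, nucleophiles, dissolving metals, enolisation to a furanolate), the γ-acyloxy-α,β-unsaturated acid, the epimerisable α-carbon of the 2-methylbutanoate, and any intermediate in which C9–H is both allylic and α to a carbonyl. Late oxidation has to distinguish three allylic positions around C7=C8 (C6, C9 and C17). The enabling feature is that ring B, read as C5–C6–C7=C8(C17)–C9–C10, is the carbon pattern of (R)-carvone: its stereocentre is C5 in the correct absolute sense, its isopropenyl group is C4 plus one geminal methyl, its carbonyl is C9, its ring methyl is C17 on C7=C8, and its α′-carbon is C10. Because C4 is then an alkene carbon, hydrogen-atom transfer makes it a tertiary radical that already carries both methyls, and a three-carbon acceptor on C10 lets this radical close ring A through the C3–C4 bond.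

## Retrosynthesis

**C17 acid and C6 ester (24 ⇒ 23 ⇒ 21 + 22).** The acid is kept as the enal until the end, so the last step is a chlorite oxidation of 23 and no carboxyl protecting group is needed. The ester C–O bond is cut next, giving hydroxy enal 21 and commercial (R)-2-methylbutanoic acid 22. Acylating before the final oxidation avoids a free γ-hydroxy acid. The forward acylation must not epimerise the acyl α-carbon.

**C6–O bond (21 ⇒ 19 ⇒ 18).** The hydroxyl is traced to the enal 18 through its dienol acetate 19: epoxidation of the γ,δ-double bond C6=C7 and collapse of the epoxy enol acetate return the enal with oxygen on C6. The alternative of a C6 ketone followed by hydride reduction would deliver hydride from the open α face and give the wrong, 6β-alcohol. An electrophilic oxygen arriving from the α face gives the required 6α-configuration directly. Acid-catalysed enol acetylation is chosen because it touches the aldehyde but not the butenolide.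

**C17 oxidation (18 ⇒ 17).** The aldehyde is cut back to the C8 methyl of butenolide 17. Selenium dioxide attacks the more substituted alkene terminus and prefers a methyl over the tertiary C9–H. Doing this after the side chain is complete avoids a doubly allylic C9–H (present in vinyl compound 14) during the oxidation.

**C12–C13 bond (17 ⇒ 14 + 15).** A B-alkyl Suzuki–Miyaura coupling joins the hydroborated vinyl group of 14 to commercial 3-bromofuran-2(5H)-one 15. Aldol or alkylation routes to α-alkyl butenolides give exocyclic isomers or need oxidation-level adjustments; the cross-coupling brings in the intact ring. The precursor 14 is a hydrocarbon with three stereocentres.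

**C11=C12 (14 ⇒ 13 ⇒ 12).** The vinyl group comes from Wittig methylenation of aldehyde 13, itself the oxidation product of alcohol 12. Compound 12 is drimenol, which gives a well-defined checkpoint for constitution and configuration. The forward steps must avoid epimerising C9 or moving the alkene into conjugation.

**C9 and the sulfone (12 ⇒ 11 ⇒ 9 ⇒ 7).** The C2–S bond is restored (reductive desulfonylation forward), then the C11–O and C9–H bonds are removed (hydroboration forward) to give diene 9, and C9=C11 is cut to ketone 7 (Peterson methylenation forward). The sulfone is removed only after the enone is gone and before any reducible group appears. Hydroboration from the α face, opposite the C10 methyl, sets C9.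

**C3–C4 bond and ring A (7 ⇒ 6).** This is the key cut. A polar C3–C4 disconnection would need a tertiary cation or a hindered tertiary nucleophile; the radical cut needs only the isopropenyl group carvone supplies and a vinyl sulfone on C10. The sulfone makes C3 the electrophilic terminus, enforces 6-endo closure, and is removable without trace. The forward reaction must transfer a hydrogen atom chemoselectively to the isopropenyl group.

**C10 substituents (6 ⇒ 3 + 4; 3 ⇒ 1).** The C10–C1 and C10–C20 bonds are cut to the α′-carbon of (R)-carvone 1. Methyl enters first; the larger electrophile 4 enters second, anti to the isopropenyl group. That order places the methyl cis and the C1 chain trans to C4, which is the arrangement required for a trans ring fusion.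

## Roads not taken

**Alternative 1:** Both rings are cut at once (C5–C10 and C8–C9). Forward, the acyclic trienal A1 undergoes an intramolecular Diels–Alder reaction under a chiral Lewis acid or iminium catalyst to give the octalin A2.
- Merits: one step forms two rings and four stereocentres, and C17 (as a protected CH2OH) and C11 (as CHO) arrive functionalised. The C6=C7 alkene is well placed for C6 oxygenation by epoxidation and β-elimination. In oxidation-state economy this road is better than the chosen one, which has to oxidise a methyl group late.
- Weak points: the dienophile carbon C10 must be β,β-disubstituted to become quaternary, and such enals are poor partners for both activation modes. The diene terminus C5 is neopentylic beside the C4 gem-dimethyl group. The four-atom tether gives slower and less selective cycloadditions than three-atom tethers, and trans fusion depends on one of two close transition states. A1 needs three defined alkene geometries and several steps, and the C8 centre is made only to be destroyed.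
- Comparison: the chosen plan sets against this a purchased absolute configuration, two substrate-controlled alkylations, and a ring closure whose regiochemistry follows from polarity rather than from a catalyst–substrate match that cannot be assumed for this hindered trienal.

**Alternative 2:** The cut is at C9–C10 and C9–C20. Forward, Cu(acac)2-catalysed decomposition of diazoketone A3 adds the C9 carbene across the exocyclic C10=C20 alkene to give the cyclopropyl ketone A4. Dissolving-metal cleavage of the C9–C20 bond would later reveal the angular methyl and a regiodefined C9 enolate.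
- Merits: the C6 oxygen is present from the start, and the C8 ketone could become the C7=C8–C17 carboxyl unit through enol triflate carbonylation. No late C–H oxidation would be needed; in that respect it is cleaner than the chosen end game.
- Weak points: A3 needs C5 and C6 set by asymmetric synthesis on a crowded cyclohexane, and C10 then depends on the facial selectivity of the carbene addition. The β-silyloxy ketone in A4 invites elimination under the reductive and basic steps that follow. Alkylating a C9 enolate next to the quaternary C10 with a functionalised two-carbon electrophile is a notoriously weak step.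
- Comparison: the chosen plan is shorter to the decalin (three steps) and relies on no neopentylic enolate alkylation; it pays with two late oxidations.

**Alternative 3:** The cut is at C8–C9. Forward, the silyl ketene acetal of the ten-membered dienyl lactone A5 undergoes a ring-contracting Ireland–Claisen rearrangement to the acid A6, which carries the C17 carboxyl and the C9 vinyl group cis to each other.
- Merits: one step closes ring B, sets C9 and delivers C17 at the acid level. The C6=C7 alkene with an acidic C8–H is ideal for epoxidation and β-elimination to the 6-hydroxy-7-ene. From A6 onward this road would be shorter than the chosen one, needing no selenium dioxide oxidation and no aldehyde–Wittig homologation.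
- Weak points: A5 needs an enantioselective ring A with C5 and quaternary C10, a Z alkene, an E allylic ester on a neopentylic carbon, and closure of a ten-membered lactone, the least favourable ring size. The transannular transition state that fixes C9 relative to C10 cannot be predicted with confidence. The β,γ-unsaturated ester may enolise towards a dienolate.
- Comparison: better downstream, weaker upstream. The chosen plan sets against it a very short, stereochemically secure route to the bicyclic core.

Key step: step 3

Remark: bromides 4 and 15 are treated as catalogue reagents. Labdane numbering is used for all intermediates (in drimane names C12 is the C8 methyl, labdane C17).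
Remark: the sulfone carbon of 7–11 is drawn as the equatorial (2α) epimer; either epimer serves, since step 6 erases the centre.

## Route

Step 1
Reactants: 1 (R)-carvone
Product: 3 (5R,6S)-2,6-dimethyl-5-(prop-1-en-2-yl)cyclohex-2-en-1-one (trans-6-methylcarvone; the minor C6 epimer is carried along), via lithium α′-enolate of carvone 2 (not isolated)
Conditions: LDA, THF, −78 °C; MeI, −78 → −20 °C
Reagents that add atoms: iodomethane, CI
Why: Kinetic deprotonation of the enone at the α′-carbon gives the cross-conjugated enolate, which is C-methylated (enolate alkylation); the new C6 centre need not be controlled because it is re-enolised in step 2.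

Step 2
Reactants: 3 trans-6-methylcarvone; 4 3-bromo-2-(phenylsulfonyl)prop-1-ene
Product: 6 (5S,6S)-2,6-dimethyl-6-[2-(phenylsulfonyl)prop-2-en-1-yl]-5-(prop-1-en-2-yl)cyclohex-2-en-1-one, via tetrasubstituted lithium enolate 5 (not isolated)
Conditions: LDA, THF, −78 → 0 °C; then 4, DMPU, −78 → −20 °C
Reagents that add atoms: none
Why: Enolate alkylation with a 2-sulfonylallyl bromide (conjugate addition–elimination, net SN2′) creates the quaternary C10; the electrophile approaches the enolate face anti to the neighbouring isopropenyl group, so the methyl ends cis and the sulfonylallyl arm trans to it, as a trans ring fusion requires.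

Step 3
Reactants: 6 sulfonylallyl ketone
Product: 7 (4aS,7S,8aS)-2,5,5,8a-tetramethyl-7-(phenylsulfonyl)-4a,5,6,7,8,8a-hexahydronaphthalen-1(4H)-one
Conditions: Fe(acac)3 (0.5 equiv), PhSiH3 (2.5 equiv), EtOH/(CH2OH)2 5:1, 60 °C, 0.02 M
Reagents that add atoms: none
Why: Fe(acac)3 and PhSiH3 in ethanol form an iron hydride that transfers a hydrogen atom to the terminal carbon of the isopropenyl group (Markovnikov), creating the second C4 methyl and a nucleophilic tertiary C4 radical. This radical adds to the unsubstituted terminus C3 of the vinyl sulfone to form C3–C4, and the α-sulfonyl radical at C2 is reduced by divalent iron and protonated by the solvent. The closest known reaction type is the iron-hydride reductive olefin coupling of donor alkenes with electron-poor alkenes, vinyl sulfones included, used here intramolecularly as a Giese cyclisation. Ring A closes in the 6-endo-trig mode, because the competing 5-exo attack would have to occur at C2, which is fully substituted, bears the sulfonyl group and is the polarity-mismatched α-carbon. The only new stereocentre is the sulfone carbon C2, set on protonation and expected to be equatorial (α), since the axial epimer would suffer 1,3-diaxial strain with the C10 and C4 β-methyls; it is removed in step 6. The trans ring fusion is not at issue: C5 and C10 were fixed in steps 1 and 2, and both bonds of the new ring are equatorial on ring B. The step needs chemoselective hydrogen-atom transfer to the electron-rich 1,1-disubstituted alkene (the enone and vinyl sulfone are electron-poor and slow acceptors) and cyclisation faster than radical reduction; the enone β-carbon C7 is out of reach (a four-membered ring would form) and dilution suppresses intermolecular addition.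

Step 4
Reactants: 7 sulfonyl decalin enone
Product: 9 2α-(phenylsulfonyl)drima-7,9(11)-diene, via β-hydroxysilane 8 (not isolated)
Conditions: Me3SiCH2Li, CeCl3, THF, −78 → 0 °C; NH4Cl work-up; then TsOH·H2O (cat.), CH2Cl2, 0 °C
Reagents that add atoms: (trimethylsilyl)methyllithium, [Li]C[Si](C)(C)C
Why: Peterson olefination: the small, weakly basic organocerium adds 1,2 to the hindered C9 ketone anti to the angular methyl, and the tertiary allylic β-hydroxysilane loses trimethylsilanol under mild acid; an extra equivalent of reagent allows for reversible deprotonation next to the sulfone.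

Step 5
Reactants: 9 sulfonyl diene
Product: 11 2α-(phenylsulfonyl)drim-7-en-11-ol, via B-alkyl-9-BBN adduct 10 (not isolated)
Conditions: 9-BBN, THF, 0 → 50 °C; then NaOH, H2O2, 0 °C → rt
Reagents that add atoms: hydrogen peroxide, OO
Why: Hydroboration–oxidation: boron adds to the terminal C11 of the exocyclic alkene and leaves the trisubstituted C7=C8 alone; hydrogen reaches C9 from the α face because the axial C10 methyl lies over the β face, giving 9α-H with the CH2OH group β and equatorial.

Step 6
Reactants: 11 sulfonyl drimenol
Product: 12 drimenol (drim-7-en-11-ol)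
Conditions: Na(Hg) (6%), Na2HPO4, MeOH/THF, −20 → 0 °C
Reagents that add atoms: none
Why: Reductive desulfonylation of an unactivated secondary alkyl phenyl sulfone by buffered sodium amalgam; at this stage only an isolated trisubstituted alkene and a primary alcohol are present, and both are inert.

Step 7
Reactants: 12 drimenol
Product: 13 drimenal (drim-7-en-11-al)
Conditions: Dess–Martin periodinane, NaHCO3, CH2Cl2, 0 °C
Reagents that add atoms: none
Why: Dess–Martin oxidation under bicarbonate buffer is near neutral and fast, which suits a β,γ-unsaturated aldehyde with an epimerisable α-carbon; the crude aldehyde is used at once.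

Step 8
Reactants: 13 drimenal
Product: 14 (1S,4aS,8aS)-1-ethenyl-2,5,5,8a-tetramethyl-1,4,4a,5,6,7,8,8a-octahydronaphthalene
Conditions: Ph3PCH3Br, KHMDS, THF, 0 °C; then 13, −78 → 0 °C
Reagents that add atoms: methyltriphenylphosphonium bromide, C[P+](c1ccccc1)(c1ccccc1)c1ccccc1.[Br-]
Why: Wittig methylenation with the salt-free, non-stabilised ylide at low temperature adds to the aldehyde faster than it deprotonates C9, so the C9 configuration and the alkene position are kept.

Step 9
Reactants: 14 vinyl decalin; 15 3-bromofuran-2(5H)-one
Product: 17 labda-7,13-dien-16,15-olide, via B-alkyl-9-BBN adduct 16 (not isolated)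
Conditions: 9-BBN, THF, 0 °C → rt; then 15, PdCl2(dppf), AsPh3, K3PO4 (aq), DMF, rt
Reagents that add atoms: none
Why: 9-BBN hydroborates the monosubstituted vinyl group selectively at C12, and the B-alkyl Suzuki–Miyaura coupling with the α-bromo-α,β-unsaturated lactone forms C12–C13 under the mild conditions established for α-halo enones (dppf is 1,1′-bis(diphenylphosphino)ferrocene).

Step 10
Reactants: 17 methyl butenolide
Product: 18 17-oxolabda-7,13-dien-16,15-olide
Conditions: SeO2, 1,4-dioxane, 80 °C
Reagents that add atoms: selenium dioxide, O=[Se]=O
Why: Riley allylic oxidation (ene reaction, then [2,3]-sigmatropic shift): selenium attacks C7 and hydrogen is taken from a substituent of the more substituted C8, where the methyl C17 is preferred over the tertiary C9–H; the electron-poor butenolide alkene is inert and the methyl is carried through to the enal.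

Step 11
Reactants: 18 enal
Product: 19 (E)-17-acetoxylabda-6,8(17),13-trien-16,15-olide
Conditions: isopropenyl acetate, TsOH·H2O (cat.), 90 °C, acetone distilled off
Reagents that add atoms: isopropenyl acetate, CC(=C)OC(C)=O
Why: Acid-catalysed enol acetylation of the enal towards its only γ-position (C6) gives the dienol acetate; the lactone carbonyl enolises far more slowly under acid, so the butenolide is untouched, and the enol geometry is of no consequence.

Step 12
Reactants: 19 dienol acetate
Product: 21 6α-hydroxy-17-oxolabda-7,13-dien-16,15-olide, via 6α,7α-epoxy enol acetate 20 (not isolated)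
Conditions: mCPBA, NaHCO3, 1,4-dioxane/H2O, 0 °C → rt
Reagents that add atoms: 3-chloroperbenzoic acid, OOC(=O)c1cccc(Cl)c1
Why: γ-Hydroxylation of an enal through its dienol acetate: the peracid epoxidises the γ,δ-double bond C6=C7 from the α face (the β face at C6 is closed by the syn-axial C10 and C4 methyls), and the epoxy enol acetate opens with loss of acetic acid to the conjugated enal, which sets 6α-OH.

Step 13
Reactants: 21 hydroxy enal; 22 (R)-2-methylbutanoic acid
Product: 23 6α-[(2R)-2-methylbutanoyloxy]-17-oxolabda-7,13-dien-16,15-olide
Conditions: DCC, DMAP (cat.), CH2Cl2, 0 °C → rt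
Reagents that add atoms: none
Why: Steglich esterification of the equatorial secondary allylic alcohol; carbodiimide activation with catalytic DMAP at low temperature avoids a ketene pathway, so the acyl α-centre is retained.

Step 14
Reactants: 23 acyloxy enal
Product: 24 6α-[(2R)-2-methylbutanoyloxy]labda-7,13-dien-16,15-olid-17-oic acid (target)
Conditions: NaClO2, NaH2PO4, 2-methylbut-2-ene, tBuOH/H2O, 0 °C → rt
Reagents that add atoms: sodium chlorite, [Na+].[O-]Cl=O
Why: Pinnick oxidation converts the α,β-unsaturated aldehyde into the acid at buffered pH with a hypochlorite scavenger; the allylic ester, the butenolide and all stereocentres are unaffected.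

## Compound list

1 | (R)-carvone, (5R)-2-methyl-5-(prop-1-en-2-yl)cyclohex-2-en-1-one | CC1=CC[C@H](CC1=O)C(C)=C | starting material
2 | lithium α′-enolate of carvone (cross-conjugated dienolate; C5 unchanged) | CC1=CC[C@@H](C(C)=C)C=C1[O-].[Li+] | intermediate
3 | (5R,6S)-2,6-dimethyl-5-(prop-1-en-2-yl)cyclohex-2-en-1-one (trans-6-methylcarvone; minor C6 epimer accompanies it) | CC1=CC[C@@H](C(C)=C)[C@H](C)C1=O | intermediate
4 | 3-bromo-2-(phenylsulfonyl)prop-1-ene | C=C(CBr)S(=O)(=O)c1ccccc1 | starting material
5 | tetrasubstituted lithium enolate of 3 | CC1=CC[C@@H](C(C)=C)C(C)=C1[O-].[Li+] | intermediate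
6 | (5S,6S)-2,6-dimethyl-6-[2-(phenylsulfonyl)prop-2-en-1-yl]-5-(prop-1-en-2-yl)cyclohex-2-en-1-one (methyl cis, sulfonylallyl trans to isopropenyl) | CC1=CC[C@@H](C(C)=C)[C@](C)(CC(=C)S(=O)(=O)c2ccccc2)C1=O | intermediate
7 | (4aS,7S,8aS)-2,5,5,8a-tetramethyl-7-(phenylsulfonyl)-4a,5,6,7,8,8a-hexahydronaphthalen-1(4H)-one (trans-fused; sulfone equatorial, 2α) | CC1=CC[C@H]2C(C)(C)C[C@H](S(=O)(=O)c3ccccc3)C[C@]2(C)C1=O | intermediate
8 | 2α-(phenylsulfonyl)-9α-[(trimethylsilyl)methyl]-11-nordrim-7-en-9β-ol (C9 configuration immaterial) | CC1=CC[C@H]2C(C)(C)C[C@H](S(=O)(=O)c3ccccc3)C[C@]2(C)[C@]1(O)C[Si](C)(C)C | intermediate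
9 | 2α-(phenylsulfonyl)drima-7,9(11)-diene | CC1=CC[C@H]2C(C)(C)C[C@H](S(=O)(=O)c3ccccc3)C[C@]2(C)C1=C | intermediate
10 | 9-[2α-(phenylsulfonyl)drim-7-en-11-yl]-9-borabicyclo[3.3.1]nonane | CC1=CC[C@H]2C(C)(C)C[C@H](S(=O)(=O)c3ccccc3)C[C@]2(C)[C@H]1CB1C2CCCC1CCC2 | intermediate
11 | 2α-(phenylsulfonyl)drim-7-en-11-ol | CC1=CC[C@H]2C(C)(C)C[C@H](S(=O)(=O)c3ccccc3)C[C@]2(C)[C@H]1CO | intermediate
12 | drimenol, [(1S,4aS,8aS)-2,5,5,8a-tetramethyl-1,4,4a,5,6,7,8,8a-octahydronaphthalen-1-yl]methanol | CC1=CC[C@H]2C(C)(C)CCC[C@]2(C)[C@H]1CO | intermediate
13 | drimenal, drim-7-en-11-al | CC1=CC[C@H]2C(C)(C)CCC[C@]2(C)[C@H]1C=O | intermediate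
14 | (1S,4aS,8aS)-1-ethenyl-2,5,5,8a-tetramethyl-1,4,4a,5,6,7,8,8a-octahydronaphthalene | CC1=CC[C@H]2C(C)(C)CCC[C@]2(C)[C@H]1C=C | intermediate
15 | 3-bromofuran-2(5H)-one | O=C1OCC=C1Br | starting material
16 | 9-{2-[(1S,4aS,8aS)-2,5,5,8a-tetramethyl-1,4,4a,5,6,7,8,8a-octahydronaphthalen-1-yl]ethyl}-9-borabicyclo[3.3.1]nonane | CC1=CC[C@H]2C(C)(C)CCC[C@]2(C)[C@H]1CCB1C2CCCC1CCC2 | intermediate
17 | labda-7,13-dien-16,15-olide, 3-{2-[(1S,4aS,8aS)-2,5,5,8a-tetramethyl-1,4,4a,5,6,7,8,8a-octahydronaphthalen-1-yl]ethyl}furan-2(5H)-one | CC1=CC[C@H]2C(C)(C)CCC[C@]2(C)[C@H]1CCC1=CCOC1=O | intermediate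
18 | 17-oxolabda-7,13-dien-16,15-olide | O=CC1=CC[C@H]2C(C)(C)CCC[C@]2(C)[C@H]1CCC1=CCOC1=O | intermediate
19 | (E)-17-acetoxylabda-6,8(17),13-trien-16,15-olide | CC(=O)O/C=C1\C=C[C@H]2C(C)(C)CCC[C@]2(C)[C@H]1CCC1=CCOC1=O | intermediate
20 | (Z)-17-acetoxy-6α,7α-epoxylabda-8(17),13-dien-16,15-olide | CC(=O)O/C=C1\[C@@H]3O[C@@H]3[C@H]2C(C)(C)CCC[C@]2(C)[C@H]1CCC1=CCOC1=O | intermediate
21 | 6α-hydroxy-17-oxolabda-7,13-dien-16,15-olide | O=CC1=C[C@H](O)[C@H]2C(C)(C)CCC[C@]2(C)[C@H]1CCC1=CCOC1=O | intermediate
22 | (R)-2-methylbutanoic acid | CC[C@@H](C)C(=O)O | starting material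
23 | 6α-[(2R)-2-methylbutanoyloxy]-17-oxolabda-7,13-dien-16,15-olide | CC[C@@H](C)C(=O)O[C@H]1C=C(C=O)[C@H](CCC2=CCOC2=O)[C@@]2(C)CCCC(C)(C)[C@H]12 | intermediate
24 | (5S,6S,9R,10R)-6-[(2R)-2-methylbutanoyloxy]labda-7,13-dien-16,15-olid-17-oic acid (CNP0150853.1) | CC[C@@H](C)C(=O)O[C@H]1C=C(C(=O)O)[C@H](CCC2=CCOC2=O)[C@@]2(C)CCCC(C)(C)[C@H]12 | target

## Step count and least certain steps

Total step count: 14. Longest linear sequence: 14 steps from 1 (fully linear; 4, 15 and 22 are purchased).

**Step 3 (key step).** The tertiary radical may be reduced before it cyclises (net hydrogenation of the isopropenyl group), hydrogen-atom transfer may also reach the vinyl sulfone, or intermolecular Giese addition to the enone of a second molecule may compete at preparative concentration. The fallback sets out from 6. Ionic Markovnikov addition of HBr (HBr in AcOH, CH2Cl2, 0 °C) to the isopropenyl group should give the tertiary bromide F1. Slow addition of Bu3SnH with AIBN in benzene at 80 °C then generates the same C4 radical under chain conditions without a metal hydride, and the same 6-endo closure onto the vinyl sulfone comes back to the route at 7.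

**Step 12.** The peracid may epoxidise the enol acetate double bond C8=C17 instead of C6=C7 (leading to oxygenation at C8), the liberated enal may undergo Baeyer–Villiger over-oxidation, or facial selectivity at C6 may be incomplete. The fallback sets out from 19. Electrophilic γ-bromination with NBS in buffered aqueous acetone at 0 °C, a known reaction of dienol acetates, should give the 6α-bromo enal F2. Silver-assisted substitution with the silver salt of 22 (from 22 and Ag2O) in toluene brings the carboxylate in from the open α face and comes back to the route at 23, bypassing 21.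

**Step 10.** Positional selectivity among C17, C9 and C6 may be poor, or oxidation may stall at the allylic alcohol or run on to over-oxidised products. The fallback sets out from 17 and replaces C–H oxidation by epoxide chemistry. mCPBA (CH2Cl2, 0 °C) epoxidises only the trisubstituted C7=C8 bond, from the α face, to the 7α,8α-epoxide F3. Al(OiPr)3 in toluene at reflux isomerises it to the exocyclic allylic alcohol F4 (7α-hydroxy-8(17)-ene). SOCl2 in Et2O transposes this with allylic shift to the primary 17-chloride F5. Oxidation of F5 with N-methylmorpholine N-oxide in MeCN (Ganem oxidation) comes back to the route at 18.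

**Step 9.** The bromobutenolide may decompose under the aqueous base faster than it couples, or the alkylborane may be lost by protodeboronation or β-hydride elimination. The fallback sets out from 14 and builds the butenolide by enolate alkylation instead of cross-coupling. 9-BBN then NaOH/H2O2 gives the primary alcohol F6. I2, PPh3 and imidazole give the iodide F7. The lithium enolate of 3-(phenylsulfanyl)dihydrofuran-2(3H)-one (LDA, THF/DMPU) is alkylated with F7 to the sulfide lactone F8. mCPBA at −78 °C gives the sulfoxide F9, whose thermal syn-elimination into the ring (toluene, 110 °C) comes back to the route at 17.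

**Step 8 (with step 7).** The β,γ-unsaturated aldehyde may epimerise at C9, or its double bond may move into conjugation, under the basic ylide before olefination is complete. The fallback sets out from 12 and never passes through a carbonyl at C11. I2, PPh3 and imidazole give drimenyl iodide F10. Displacement with lithiated methyl phenyl sulfoxide (LDA, THF/DMPU) gives the homologated phenyl sulfoxide F11. Thermal syn-elimination (toluene, 110 °C, CaCO3), which can only take a hydrogen from C11, comes back to the route at 14, bypassing 13.

**Step 2.** Facial selectivity at the new quaternary centre may be incomplete, O-alkylation may compete, or a second enolate may add to the vinyl sulfone of the product. The fallback sets out from 3. The same enolate is alkylated with 2,3-dibromopropene, a simple allylic halide that cannot undergo the second addition, to give the 2-bromoallyl ketone F12. CuI/L-proline-catalysed coupling of the vinyl bromide with PhSO2Na in DMSO at 90 °C installs the sulfone and comes back to the route at 6.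

## Further compounds

F1 | step 3 | tertiary bromide, 5-(2-bromopropan-2-yl) analogue of 6 (HBr adduct at the isopropenyl group) | CC1=CC[C@@H](C(C)(C)Br)[C@](C)(CC(=C)S(=O)(=O)c2ccccc2)C1=O
F2 | step 12 | 6α-bromo-17-oxolabda-7,13-dien-16,15-olide | O=CC1=C[C@H](Br)[C@H]2C(C)(C)CCC[C@]2(C)[C@H]1CCC1=CCOC1=O
F3 | step 10 | 7α,8α-epoxylabd-13-en-16,15-olide | C[C@@]12O[C@@H]1C[C@H]3C(C)(C)CCC[C@]3(C)[C@H]2CCC1=CCOC1=O
F4 | step 10 | 7α-hydroxylabda-8(17),13-dien-16,15-olide | C=C1[C@H](O)C[C@H]2C(C)(C)CCC[C@]2(C)[C@H]1CCC1=CCOC1=O
F5 | step 10 | 17-chlorolabda-7,13-dien-16,15-olide | ClCC1=CC[C@H]2C(C)(C)CCC[C@]2(C)[C@H]1CCC1=CCOC1=O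
F6 | step 9 | 2-[(1S,4aS,8aS)-2,5,5,8a-tetramethyl-1,4,4a,5,6,7,8,8a-octahydronaphthalen-1-yl]ethan-1-ol | CC1=CC[C@H]2C(C)(C)CCC[C@]2(C)[C@H]1CCO
F7 | step 9 | (1S,4aS,8aS)-1-(2-iodoethyl)-2,5,5,8a-tetramethyl-1,4,4a,5,6,7,8,8a-octahydronaphthalene | CC1=CC[C@H]2C(C)(C)CCC[C@]2(C)[C@H]1CCI
F8 | step 9 | 3-(phenylsulfanyl)-3-{2-[(1S,4aS,8aS)-2,5,5,8a-tetramethyl-1,4,4a,5,6,7,8,8a-octahydronaphthalen-1-yl]ethyl}dihydrofuran-2(3H)-one (both C3 epimers) | CC1=CC[C@H]2C(C)(C)CCC[C@]2(C)[C@H]1CCC1(Sc2ccccc2)CCOC1=O
F9 | step 9 | 3-(phenylsulfinyl) analogue of F8 (mixture at sulfur and C3) | CC1=CC[C@H]2C(C)(C)CCC[C@]2(C)[C@H]1CCC1(S(=O)c2ccccc2)CCOC1=O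
F10 | step 8 | drimenyl iodide, 11-iododrim-7-ene | CC1=CC[C@H]2C(C)(C)CCC[C@]2(C)[C@H]1CI
F11 | step 8 | {2-[(1S,4aS,8aS)-2,5,5,8a-tetramethyl-1,4,4a,5,6,7,8,8a-octahydronaphthalen-1-yl]ethyl} phenyl sulfoxide (mixture at sulfur) | CC1=CC[C@H]2C(C)(C)CCC[C@]2(C)[C@H]1CCS(=O)c1ccccc1
F12 | step 2 | (5S,6S)-6-(2-bromoprop-2-en-1-yl)-2,6-dimethyl-5-(prop-1-en-2-yl)cyclohex-2-en-1-one | CC1=CC[C@@H](C(C)=C)[C@](C)(CC(Br)=C)C1=O
A1 | alternative 1 | (2E,8E,10E)-12-[(4-methoxybenzyl)oxy]-3,7,7-trimethyldodeca-2,8,10-trienal | O=C/C=C(\C)CCCC(C)(C)/C=C/C=C/COCc1ccc(OC)cc1
A2 | alternative 1 | trans-fused 2-[(4-methoxybenzyl)oxymethyl]-5,5,8a-trimethyl-1,2,4a,5,6,7,8,8a-octahydronaphthalene-1-carbaldehyde | C1=C[C@H](COCc3ccc(OC)cc3)[C@H](C=O)[C@@]2(C)CCCC(C)(C)[C@H]12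
A3 | alternative 2 | 4-[(tert-butyldimethylsilyl)oxy]-1-diazo-4-(2,2-dimethyl-6-methylidenecyclohexyl)butan-2-one | [N-]=[N+]=CC(=O)C[C@H](O[Si](C)(C)C(C)(C)C)[C@@H]1C(=C)CCCC1(C)C
A4 | alternative 2 | 6α-(tert-butyldimethylsilyloxy)-4,4-dimethyl-9,10-methanodecalin-8-one (tricyclic cyclopropyl ketone) | CC(C)(C)[Si](C)(C)O[C@H]1CC(=O)[C@@H]3C[C@@]32CCCC(C)(C)[C@H]12
A5 | alternative 3 | ten-membered dienyl lactone fused to ring A (Z alkene C6=C7, E allylic ester alkene C9=C11) | O=C1C/C=C\[C@H]2C(C)(C)CCC[C@]2(C)/C=C/CO1
A6 | alternative 3 | trans-fused 1-ethenyl-5,5,8a-trimethyl-1,2,4a,5,6,7,8,8a-octahydronaphthalene-2-carboxylic acid (vinyl and carboxyl cis) | C1=C[C@H](C(=O)O)[C@H](C=C)[C@@]2(C)CCCC(C)(C)[C@H]12
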